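In the first seconds of this flask the substrate leaves by two routes at once, and I want to reckon how they share it.

    substrate ⇌ intermediate A (K1 = 1.7, k1 = 0.11 s⁻¹)
    intermediate A → target (k2 = 0.79 s⁻¹)
    substrate ⇌ intermediate B (K3 = 1.2, k3 = 0.077 s⁻¹)
    2 substrate → self-condensation product (k4 = 1.8 M⁻¹ s⁻¹)

substrate 0.14 M; time 1.0 h

- percent here means substrate units held: one self-condensation product counts as two
- for a step with 2 of a species take k times the square, and two of it per event
- the reaction counts as stopped when no species that holds the substrate changes by six tenths of a point or more over the second half of the time
- run time (flask): 1.0 h

1. why nothing more happens at 1.0 h, or that something still does (forward and back rates have come level / it is still moving / all of the substrate has reacted)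
2. conversion of substrate at 1.0 h
3. amount of target at 1.0 h, in percent of the substrate charged

I turn the constants into times at the charge. Self-condensation gives the substrate a first half-life of 1.98 s, shorter than the 6.30 s of its forward passage into intermediate A. Intermediate A lives 1.17 s, shorter than the 1.98 s half-life of its feed by a factor of just 1.69, so I do not hold it in steady state. I need only its exits: each intermediate A goes forward to target or back to substrate, so over the whole run 92.4% of what enters goes on to target. Summed over the run, the route to target therefore counts as a first-order drain of 0.102 s⁻¹. That gives 0.0282 M as the crossover concentration, the [substrate] at which the two routes use substrate equally. The charge stands 4.96 times above it. Integrating the split over the falling [substrate], the target yield is the natural logarithm of one plus that ratio, divided by the ratio, which gives 36.0%.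

The weak link is intermediate B, which I have ignored. It comes level with substrate in about 7.08 s, longer than 1.98 s, so it matters later rather than at the start. Taken as level, it holds part of the pool out of both routes, and the crossover of the pool is then 0.0621 M. The same formula then gives 52.4%. The flask begins like the first case and leans towards the second, so I commit to the midpoint, 44.2%. In the tail intermediate B returns at 0.0642 s⁻¹, slower than the drain of 0.102 s⁻¹, so I do not take it as level there and solve substrate and intermediate B together. The slower decay rate is 0.0308 s⁻¹, a lifetime of 32.5 s, far shorter than 1.0 h, so I expect conversion of 100%.

The forecast says that all of the substrate has reacted, with conversion 100% and target 46%, higher than my 44.2%. Its opening ground is “The pool drains through irreversible exits, target and dimer”.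

The simulation answers that all of the substrate has reacted, with conversion 100% and target 43.6%.

This flask's target lies between 36.0% and 52.4%, and it already reads 43.6% at 0.100 h; reading later changes nothing. The self-condensation product holds 56.4%. In the neighbouring flask, charged with 0.035 M of substrate, the charge is 1.24 times the crossover concentration. The same formula gives 65.1% without intermediate B and 79.3% with it level, a midpoint of 72.2%. The neighbouring flask's simulated target is 72.5%.

The constants are those of an exercise; no experiment stands behind them.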